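**Plan**
- The retrosynthesis cuts O1–C8a and C4–C4a together. These two bonds tie ring C to the neighbouring carbons C8a and C4a of ring A. The cut leaves 3,5-dimethoxybenzyne and an (S)-β-oxy ester chain O1–C2–C3–C4 that already carries ring B.
- Enabling feature: O1 and the C4 acyl carbon are ortho to each other on ring A, and the C5 methoxy group stands next to C4a. The aryne is therefore polarised to accept oxygen at C8a and to carry the carbanion at C4a, within reach of the ester carbon C4 for a six-membered closure.
- Forward: fragment 1, the aryne precursor, comes from 3,5-dimethoxyphenol in two steps. Fragment 2 comes from a commercial β-keto ester in two steps. Ring C arises last, in the step that joins the two fragments.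
- Stereochemistry: the only stereocentre, C2 (S), is set by catalyst control in a Noyori transfer hydrogenation. It is carried on with its C–O bond never broken.
- Helpers: the O-SiMe3 group (a proton-free alkoxide source) and the C-SiMe3/OTf pair (the aryne source) are all lost within the key step.

Key step: step 5

Remark: C2 of the target is (S) (O1 > C1' of ring B > C3 > H). Compounds 1 and 7 are taken as commercial.

**Step 1**
Reactants: 1 3,5-dimethoxyphenol
Product: 2 2-bromo-3,5-dimethoxyphenol
Conditions: NBS (1.0 equiv), CH2Cl2, −78 °C to rt
Reagents that add atoms: N-bromosuccinimide, O=C1CCC(=O)N1Br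
Why: Electrophilic aromatic bromination of an activated phenol, in which the two equivalent positions ortho to OH and para to a methoxy group should be attacked in preference to C4, which is flanked by two methoxy groups, while one equivalent of NBS at low temperature limits dibromination.

**Step 2**
Reactants: 2 2-bromo-3,5-dimethoxyphenol
Product: 6 3,5-dimethoxy-2-(trimethylsilyl)phenyl trifluoromethanesulfonate, via aryl trimethylsilyl ether 3 (not isolated), via aryllithium 4 (not isolated), via lithium silylphenoxide 5 (not isolated)
Conditions: HMDS, THF, reflux, then evaporation; n-BuLi, THF, −78 °C; Tf2O, −78 to 0 °C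
Reagents that add atoms: hexamethyldisilazane, C[Si](C)(C)N[Si](C)(C)C; trifluoromethanesulfonic anhydride, O=S(=O)(OS(=O)(=O)C(F)(F)F)C(F)(F)F
Why: This is the standard sequence to ortho-silylaryl triflates (O-silylation, bromine–lithium exchange, retro-Brook shift of silicon from oxygen to the carbanion driven by phenoxide formation, then O-triflation), and none of it touches the methoxy groups.

**Step 3**
Reactants: 7 ethyl 3-oxo-3-(3,4,5-trimethoxyphenyl)propanoate
Product: 8 ethyl (S)-3-hydroxy-3-(3,4,5-trimethoxyphenyl)propanoate
Conditions: RuCl[(S,S)-TsDPEN](p-cymene) (cat.), HCO2H/Et3N (5:2), 30 °C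
Reagents that add atoms: none
Why: Noyori asymmetric transfer hydrogenation of an aryl ketone, in which the (S,S)-catalyst delivers hydride and proton through the six-membered outer-sphere transition state with the aryl group held under the η6-arene by a CH/π contact, so that the (S)-carbinol should form as with acetophenone (same CIP order O > aryl > CH2).

**Step 4**
Reactants: 8 ethyl (S)-3-hydroxy-3-(3,4,5-trimethoxyphenyl)propanoate
Product: 9 ethyl (S)-3-(3,4,5-trimethoxyphenyl)-3-(trimethylsilyloxy)propanoate
Conditions: TMSCl, imidazole, CH2Cl2, 0 °C
Reagents that add atoms: chlorotrimethylsilane, C[Si](C)(C)Cl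
Why: Standard silylation of a secondary alcohol, which replaces the only O–H proton by a group that fluoride removes in the key step and does not involve the stereocentre.

**Step 5**
Reactants: 6 3,5-dimethoxy-2-(trimethylsilyl)phenyl trifluoromethanesulfonate; 9 ethyl (S)-3-(3,4,5-trimethoxyphenyl)-3-(trimethylsilyloxy)propanoate
Product: 13 (S)-5,7-dimethoxy-2-(3,4,5-trimethoxyphenyl)chroman-4-one, via 3,5-dimethoxybenzyne 10 (not isolated), via potassium alkoxide 11 (not isolated), via aryl anion 12 (not isolated)
Conditions: 6 (1.5 equiv, slow addition), KF, 18-crown-6, THF, −20 °C to rt; pH 7 phosphate buffer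
Reagents that add atoms: none
Why: Proposed new method: fluoride removes the C-silyl group of 6 with loss of triflate to give aryne 10 and reversibly removes the O-silyl group of 9 to give a low stationary concentration of the proton-free alkoxide 11; O-attack of 11 on 10 forms O1–C8a and leaves aryl anion 12 at C4a, which forms C4a–C4 by addition–elimination at the ethyl ester, and the expelled ethoxide is capped as EtOSiMe3 by Me3SiF or by 9, so that no strong base builds up. The closest known reaction types are the fluoride-promoted annulation of arynes by salicylate esters to xanthones and the insertion of arynes into the amide bond of N–H β-lactams to 2,3-dihydroquinolin-4-ones; an aliphatic, enolisable β-silyloxy ester has not been shown in this role. Ring C closes in the 6-exo-trig mode (carbanion C4a on the ester carbonyl C4, carbonyl oxygen outside the ring). No stereocentre is created: C2 comes from 9 and its C–O and C–H bonds are not touched, so (S) is retained as long as retro-aldol cleavage of 11 and enolisation with ring opening of 13 stay slow, which the low temperature, the capped ethoxide and the buffered quench are meant to secure. Regioselectivity is needed and is secured by the methoxy group on the carbon next to the triple bond of 10 (later C5), which distorts and polarises the aryne so that the nucleophile enters at the remote carbon (C8a) and the charge develops beside the C–OMe bond (C4a), the second methoxy group being too remote to override this. Acyl capture by 12 in preference to protonation is served by the absence of any O–H or N–H bond, by THF in place of acetonitrile and by the six-membered transition state.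

**Compound list**
1 | 3,5-dimethoxyphenol | COc1cc(O)cc(OC)c1 | starting material
2 | 2-bromo-3,5-dimethoxyphenol | COc1cc(O)c(Br)c(OC)c1 | intermediate
3 | (2-bromo-3,5-dimethoxyphenoxy)trimethylsilane | COc1cc(O[Si](C)(C)C)c(Br)c(OC)c1 | intermediate
4 | [2,4-dimethoxy-6-(trimethylsilyloxy)phenyl]lithium | [Li]c1c(OC)cc(OC)cc1O[Si](C)(C)C | intermediate
5 | lithium 3,5-dimethoxy-2-(trimethylsilyl)phenoxide | [Li+].COc1cc([O-])c([Si](C)(C)C)c(OC)c1 | intermediate
6 | 3,5-dimethoxy-2-(trimethylsilyl)phenyl trifluoromethanesulfonate | COc1cc(OS(=O)(=O)C(F)(F)F)c([Si](C)(C)C)c(OC)c1 | intermediate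
7 | ethyl 3-oxo-3-(3,4,5-trimethoxyphenyl)propanoate | CCOC(=O)CC(=O)c1cc(OC)c(OC)c(OC)c1 | starting material
8 | ethyl (S)-3-hydroxy-3-(3,4,5-trimethoxyphenyl)propanoate | O[C@H](c1cc(OC)c(OC)c(OC)c1)CC(=O)OCC | intermediate
9 | ethyl (S)-3-(3,4,5-trimethoxyphenyl)-3-(trimethylsilyloxy)propanoate | C[Si](C)(C)O[C@H](c1cc(OC)c(OC)c(OC)c1)CC(=O)OCC | intermediate
10 | 3,5-dimethoxybenzyne | COC1=CC(OC)=CC#C1 | intermediate
11 | potassium (S)-3-ethoxy-3-oxo-1-(3,4,5-trimethoxyphenyl)propan-1-olate | [K+].[O-][C@H](c1cc(OC)c(OC)c(OC)c1)CC(=O)OCC | intermediate
12 | potassium salt of the aryl anion, ethyl (S)-3-(3,5-dimethoxyphenoxy)-3-(3,4,5-trimethoxyphenyl)propanoate deprotonated at C2 of the phenoxy ring | [K+].COc1cc(OC)[c-]c(c1)O[C@H](c1cc(OC)c(OC)c(OC)c1)CC(=O)OCC | intermediate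
13 | (S)-5,7-dimethoxy-2-(3,4,5-trimethoxyphenyl)chroman-4-one | COc1cc(OC)c2c(c1)O[C@H](c1cc(OC)c(OC)c(OC)c1)CC2=O | target

**Total step count:** 5. **Longest linear sequence:** 3 steps (1 → 2 → 6 → 13, or 7 → 8 → 9 → 13).

**Steps most likely to fail**

**Step 5 (Proposed new method).**
- Proton transfer to the aryl anion, from the α-methylene group or from traces of water, may outrun acyl capture. The sequence would then stop at plain O-arylation and could go on to β-elimination.
- Retro-aldol cleavage or β-elimination may occur at the alkoxide stage.
- Fluoride-induced enolisation of the product, with reversible opening of ring C, would erode the configurational purity.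
- The fallback uses known chemistry and makes the two bonds one after the other, with the C–O bond formed by SN2 inversion instead of aryne capture. It sets out from 7 and 2 and comes back at 13.
- Transfer hydrogenation of 7 with the enantiomeric catalyst RuCl[(R,R)-TsDPEN](p-cymene) in HCO2H/Et3N would give ethyl (R)-3-hydroxy-3-(3,4,5-trimethoxyphenyl)propanoate F1. MeNHOMe·HCl and i-PrMgCl in THF at −20 °C would convert it into the (R)-β-hydroxy Weinreb amide F2.
- A Mitsunobu reaction of F2 with bromophenol 2 (PPh3, DIAD, THF, 0 °C) would form O1–C2 with inversion and give the (S)-aryl ether F3.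
- n-BuLi in THF at −78 °C would give, by bromine–lithium exchange, the aryllithium F4. This closes ring C on the Weinreb amide (Parham cyclisation) and gives 13 after a cold quench with aqueous NH4Cl.

**Step 1.**
- Poor regioselectivity (attack at C4 between the two methoxy groups) and over-bromination would cost material and make separation difficult.
- The fallback replaces electrophilic substitution by directed ortho-metalation. It sets out from 1, comes back at 6, and also bypasses step 2.
- Isopropyl isocyanate with catalytic Et3N in CH2Cl2 would give 3,5-dimethoxyphenyl N-isopropylcarbamate F5.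
- In one flask, TBSOTf and TMEDA in Et2O would give the N-silylated carbamate F6. n-BuLi/TMEDA at −78 °C would lithiate the position between the carbamate and a methoxy group to give the ortho-lithio carbamate F7. TMSCl would then give the doubly silylated carbamate F8, and a mildly acidic work-up would give 3,5-dimethoxy-2-(trimethylsilyl)phenyl N-isopropylcarbamate F9.
- DBU and Et2NH in MeCN at 40 °C would release 3,5-dimethoxy-2-(trimethylsilyl)phenol F10, which PhNTf2 added to the same flask would convert into 6.

**Step 3.**
- Insufficient facial selectivity, or a slow reduction of the partly enolised β-keto ester, would lower the enantiomeric purity of everything that follows.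
- The fallback uses resolution in place of asymmetric catalysis. It sets out from 7 and comes back at 8.
- NaBH4 in EtOH at 0 °C would give the racemic hydroxy ester F11.
- Lipase from Burkholderia cepacia with vinyl acetate in MTBE should acylate the (R)-alcohol faster, following the empirical size rule for secondary carbinols with aryl as the large group. This would give the (R)-acetate F12, and the unreacted (S)-alcohol 8 would be separated by chromatography.

**Further compounds**
F1 | step 5 | ethyl (R)-3-hydroxy-3-(3,4,5-trimethoxyphenyl)propanoate | O[C@@H](c1cc(OC)c(OC)c(OC)c1)CC(=O)OCC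
F2 | step 5 | (R)-3-hydroxy-N-methoxy-N-methyl-3-(3,4,5-trimethoxyphenyl)propanamide | O[C@@H](c1cc(OC)c(OC)c(OC)c1)CC(=O)N(C)OC
F3 | step 5 | (S)-3-(2-bromo-3,5-dimethoxyphenoxy)-N-methoxy-N-methyl-3-(3,4,5-trimethoxyphenyl)propanamide | COc1cc(OC)c(Br)c(c1)O[C@H](c1cc(OC)c(OC)c(OC)c1)CC(=O)N(C)OC
F4 | step 5 | aryllithium from F3 (lithium in place of bromine) | COc1cc(OC)c([Li])c(c1)O[C@H](c1cc(OC)c(OC)c(OC)c1)CC(=O)N(C)OC
F5 | step 1 | 3,5-dimethoxyphenyl N-isopropylcarbamate | CC(C)NC(=O)Oc1cc(OC)cc(OC)c1
F6 | step 1 | 3,5-dimethoxyphenyl N-(tert-butyldimethylsilyl)-N-isopropylcarbamate | CC(C)N(C(=O)Oc1cc(OC)cc(OC)c1)[Si](C)(C)C(C)(C)C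
F7 | step 1 | 2-lithio-3,5-dimethoxyphenyl N-(tert-butyldimethylsilyl)-N-isopropylcarbamate | CC(C)N(C(=O)Oc1cc(OC)cc(OC)c1[Li])[Si](C)(C)C(C)(C)C
F8 | step 1 | 3,5-dimethoxy-2-(trimethylsilyl)phenyl N-(tert-butyldimethylsilyl)-N-isopropylcarbamate | CC(C)N(C(=O)Oc1cc(OC)cc(OC)c1[Si](C)(C)C)[Si](C)(C)C(C)(C)C
F9 | step 1 | 3,5-dimethoxy-2-(trimethylsilyl)phenyl N-isopropylcarbamate | CC(C)NC(=O)Oc1cc(OC)cc(OC)c1[Si](C)(C)C
F10 | step 1 | 3,5-dimethoxy-2-(trimethylsilyl)phenol | COc1cc(O)c([Si](C)(C)C)c(OC)c1
F11 | step 3 | racemic ethyl 3-hydroxy-3-(3,4,5-trimethoxyphenyl)propanoate | OC(c1cc(OC)c(OC)c(OC)c1)CC(=O)OCC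
F12 | step 3 | ethyl (R)-3-acetoxy-3-(3,4,5-trimethoxyphenyl)propanoate | CC(=O)O[C@@H](c1cc(OC)c(OC)c(OC)c1)CC(=O)OCC
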